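Numbering: C1 = methyl-bearing fusion carbon, C2–C3 = CH2, C4 = isopropyl carbinol, C5 = fusion CH, C6 = acyloxy carbon, C7 = ketone, C8–C9 = diol, C10 = CH2. The seven-membered ring (C1, C5–C10) is cut at C7–C8. Since C9 and C5 are joined through C10 and C1, an oxygen bridge makes an oxolane (O–C9–C10–C1–C5) cis-fused to the cyclopentane (C1–C5); an ethylidene on C9 and a vinyl on C5 make it an allyl vinyl ether. One Claisen shift forms C7–C8, breaks C5–O and gives the hydroazulenone with C9=O and C5=C6. The precursor, a lactone-derived enol ether, also carries C4 as a ketal.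

Key step: step 7

Conventions: carbocyclic intermediates are named on the bicyclo[5.3.0]decane skeleton with the numbering above; α is the face of the C1 methyl group, β the opposite face.

Assumption: the sense of induction known for phosphinooxazoline ligands in decarboxylative allylation of 2-methylcycloalkanone enol carbonates ((S)-ligand gives the (S)-ketone) is taken to hold for the ketal-bearing enolate, hence the (R)-ligand; were it reversed, the (S)-ligand would be used with no other change.

Step 1
Reactants: 1 3-methylcyclopentane-1,2-dione (enol form: 2-hydroxy-3-methylcyclopent-2-en-1-one); 2 ethylene glycol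
Product: 3 7-methyl-1,4-dioxaspiro[4.4]nonan-6-one (racemic)
Conditions: HOCH2CH2OH (1.1 equiv), p-TsOH·H2O (cat.), benzene, reflux, Dean–Stark
Reagents that add atoms: ethylene glycol, OCCO
Why: Acid-catalysed ketalisation with azeotropic removal of water should occur at the carbonyl remote from the methyl group, after which the enol tautomerises to the 2-methyl ketone; the C–H stereocentre so formed is erased in step 2.

Step 2
Reactants: 3 7-methyl-1,4-dioxaspiro[4.4]nonan-6-one; 4 allyl chloroformate
Product: 6 allyl 7-methyl-1,4-dioxaspiro[4.4]non-6-en-6-yl carbonate, via sodium enolate 5 (not isolated)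
Conditions: NaN(SiMe3)2, THF, −78 to −30 °C; then ClCO2CH2CH=CH2, −78 °C to rt
Reagents that add atoms: allyl chloroformate, C=CCOC(Cl)=O
Why: The ketal carbon leaves only the methyl-bearing α-carbon enolisable, so enolate formation is regiospecific and the hard chloroformate should acylate the hindered tetrasubstituted enolate on oxygen (enol carbonate formation), while any C-acylated β-keto ester would enter step 3 in the same way.

Step 3
Reactants: 6 allyl 7-methyl-1,4-dioxaspiro[4.4]non-6-en-6-yl carbonate
Product: 7 (R)-7-allyl-7-methyl-1,4-dioxaspiro[4.4]nonan-6-one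
Conditions: Pd2(dba)3 (2.5 mol %), (R)-(CF3)3-t-BuPHOX (6 mol %), toluene, 30 °C
Reagents that add atoms: none
Why: Decarboxylative asymmetric allylic alkylation: zerovalent palladium ionises the allyl carbonate, carbon dioxide is lost and the chiral phosphinooxazoline palladium allyl enolate forms the C–C bond within the coordination sphere, which should set the quaternary carbon C1 as R under ligand control.

Step 4
Reactants: 7 (R)-7-allyl-7-methyl-1,4-dioxaspiro[4.4]nonan-6-one; 8 ozone; 9 methanol
Product: 10 methyl 2-[(7R)-7-methyl-6-oxo-1,4-dioxaspiro[4.4]nonan-7-yl]acetate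
Conditions: O3, NaOH (2.5 M in MeOH), CH2Cl2, −78 °C
Reagents that add atoms: ozone, [O-][O+]=O; methanol, CO
Why: Ozonolysis in methanolic sodium hydroxide turns a terminal alkene directly into the methyl ester (base-induced dehydration of the methoxy hydroperoxide), and the ketone, which has no α-hydrogen, and the ketal should be inert to the cold basic medium.

Step 5
Reactants: 10 methyl 2-[(7R)-7-methyl-6-oxo-1,4-dioxaspiro[4.4]nonan-7-yl]acetate; 11 vinylmagnesium bromide
Product: 13 cis-fused vinyl lactone (3aR,6aS)-3a-methyl-6a-vinyltetrahydrospiro[cyclopenta[b]furan-6,2'-[1,3]dioxolan]-2(3H)-one, via cerium alkoxide 12 (not isolated)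
Conditions: CH2=CHMgBr, CeCl3, THF, −78 °C to rt; aq. NH4Cl
Reagents that add atoms: vinylmagnesium bromide, C=C[Mg]Br
Why: Organocerium 1,2-addition should take the non-enolisable ketone in preference to the ester and approach anti to the acetate arm (held by chelation to the metal on the ketone oxygen), and the alkoxide cis to that arm closes the γ-lactone by 5-exo-trig acyl substitution, fixing C5 with vinyl cis to methyl; the minor C5 epimer cannot lactonise and is removed as its hydroxy ester.

Step 6
Reactants: 13 cis-fused vinyl lactone; 14 1,1-dibromoethane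
Product: 15 (3aR,6aS)-2-[(Z)-ethylidene]-3a-methyl-6a-vinylhexahydrospiro[cyclopenta[b]furan-6,2'-[1,3]dioxolane], i.e. cis-fused (Z)-3-ethylidene-5-methyl-1-vinyl-2-oxabicyclo[3.3.0]octane with an 8,8-ethylenedioxy group
Conditions: CH3CHBr2, Zn, TiCl4, TMEDA, PbCl2 (cat.), THF, 0 °C to rt; basic alumina
Reagents that add atoms: 1,1-dibromoethane, CC(Br)Br
Why: Takai–Utimoto alkylidenation of the ester-type carbonyl by the geminal dimetal reagent (oxametallacyclobutane formation and cycloreversion) should give the (Z)-enol ether with methyl cis to the ring oxygen and leave the vinyl group and the ketal untouched; either enol ether geometry would feed the same ring expansion.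

Step 7
Reactants: 15 cis-fused (Z)-3-ethylidene-5-methyl-1-vinyl-8,8-ethylenedioxy-2-oxabicyclo[3.3.0]octane
Product: 16 (1R)-4,4-ethylenedioxy-1,8-dimethylbicyclo[5.3.0]dec-5-en-9-one (both C8 epimers)
Conditions: toluene (0.02 M), i-Pr2NEt (0.2 equiv), base-washed sealed tube, 185 °C
Reagents that add atoms: none
Why: Heating the allyl vinyl ether C8=C9–O–C5–C6=C7 should trigger a concerted [3,3]-sigmatropic (Claisen) shift in which the C7–C8 bond forms as the C5–O bond breaks, and the gain of the C9 carbonyl makes it irreversible. The closest known reaction type is the thermal ring expansion of 2-alkylidene-5-vinyltetrahydrofurans to cyclohept-4-enones. The seven-membered carbocycle (C1, C5–C10) closes by this intramolecular sigmatropic C–C bond formation, enlarging the oxolane by two carbons, and the ring constraints allow only a boat-like six-atom array, which is why the new C5=C6 bond is cis within the ring. The only new stereocentre, C8, is governed by the enol ether geometry and the boat array but is of no consequence because C8 becomes trigonal in step 8, while C1 is untouched and C5 ceases to be stereogenic. The step needs the exocyclic enol ether to react as such: the cis ring fusion holds the vinyl group and the ethylidene carbon on the same side within bonding distance, and the amine additive and base-washed vessel prevent acid-catalysed migration of the enol ether double bond into the ring, hydrolysis and ketal loss. The C4 ketal carbon carries no hydrogen, so no ene or elimination pathway opens at that position.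

Step 8
Reactants: 16 (1R)-4,4-ethylenedioxy-1,8-dimethylbicyclo[5.3.0]dec-5-en-9-one; 17 trifluoromethanesulfonic anhydride
Product: 18 (1R)-4,4-ethylenedioxy-1,8-dimethylbicyclo[5.3.0]deca-5,8-dien-9-yl trifluoromethanesulfonate
Conditions: Tf2O, 2,6-di-tert-butyl-4-methylpyridine, CH2Cl2, 0 °C to rt
Reagents that add atoms: trifluoromethanesulfonic anhydride, O=S(=O)(OS(=O)(=O)C(F)(F)F)C(F)(F)F
Why: Enol triflate formation under equilibrating conditions (elimination from the O-triflyl oxocarbenium ion with a hindered pyridine) should give the tetrasubstituted C8=C9 isomer and not the C9=C10 isomer, and it erases the C8 stereocentre.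

Step 9
Reactants: 18 enol triflate
Product: 19 (1R)-4,4-ethylenedioxy-1,8-dimethylbicyclo[5.3.0]deca-5,8-diene
Conditions: Pd(OAc)2 (5 mol %), PPh3, HCO2H, n-Bu3N, DMF, 60 °C
Reagents that add atoms: none
Why: Palladium-catalysed formate reduction of the enol triflate (oxidative addition, formate decarboxylation to a palladium hydride, C–H reductive elimination) should replace the triflate by hydrogen without moving either double bond.

Step 10
Reactants: 19 skipped diene; 20 N-methylmorpholine N-oxide; 21 water
Product: 22 (1R)-4,4-ethylenedioxy-1,8α-dimethylbicyclo[5.3.0]dec-5-ene-8β,9β-diol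
Conditions: OsO4 (2 mol %), NMO, acetone/H2O (10:1), 0 °C to rt
Reagents that add atoms: N-methylmorpholine N-oxide, C[N+]1([O-])CCOCC1; water, O
Why: Upjohn dihydroxylation is a suprafacial addition that gives the cis-diol, should select the open C8=C9 alkene over C5=C6 (flanked by the quaternary C1 and the ketal carbon C4), and should occur on the β face because the pseudo-axial C1 methyl group shields the α face of C9.

Step 11
Reactants: 22 8β,9β-diol; 23 tert-butyldimethylsilyl trifluoromethanesulfonate
Product: 24 (1R)-9β-(tert-butyldimethylsilyloxy)-4,4-ethylenedioxy-1,8α-dimethylbicyclo[5.3.0]dec-5-en-8β-ol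
Conditions: TBSOTf (1.1 equiv), 2,6-lutidine, CH2Cl2, −78 °C
Reagents that add atoms: tert-butyldimethylsilyl trifluoromethanesulfonate, CC(C)(C)[Si](C)(C)OS(=O)(=O)C(F)(F)F
Why: Silyl ether formation should discriminate the secondary C9 hydroxyl from the tertiary C8 hydroxyl on steric grounds at low temperature.

Step 12
Reactants: 24 9-silyl ether; 25 tert-butyl hydroperoxide
Product: 26 (1R)-9β-(tert-butyldimethylsilyloxy)-4,4-ethylenedioxy-8β-hydroxy-1,8α-dimethylbicyclo[5.3.0]dec-5-en-7-one
Conditions: Rh2(cap)4 (1 mol %), t-BuOOH (70% aq.), K2CO3, ClCH2CH2Cl, 40 °C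
Reagents that add atoms: tert-butyl hydroperoxide, CC(C)(C)OO
Why: Dirhodium caprolactamate/hydroperoxide allylic oxidation proceeds by hydrogen abstraction and peroxide trapping, and C7 is the only allylic carbon that bears hydrogen (C4 is the ketal carbon, C1 is quaternary), so the enone can form only at C7.

Step 13
Reactants: 26 enone
Product: 27 (1R)-9β-(tert-butyldimethylsilyloxy)-4,4-ethylenedioxy-8β-hydroxy-1,8α-dimethyl-5β-H-bicyclo[5.3.0]decan-7-one (trans-fused)
Conditions: [Ir(cod)(PCy3)(py)]PF6 (10 mol %), H2 (1 atm), CH2Cl2, rt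
Reagents that add atoms: none
Why: Hydroxyl-directed homogeneous hydrogenation: the cationic iridium catalyst should bind the β-oriented tertiary C8 hydroxyl and deliver both hydrogens to the β face of C5=C6, which sets H-5 anti to the C1 methyl group (trans ring fusion).

Step 14
Reactants: 27 trans-fused ketone; 28 2-(phenylsulfonyl)-3-phenyloxaziridine
Product: 30 (1R)-9β-(tert-butyldimethylsilyloxy)-4,4-ethylenedioxy-6β,8β-dihydroxy-1,8α-dimethyl-5β-H-bicyclo[5.3.0]decan-7-one, via dipotassium enolate 29 (not isolated)
Conditions: KN(SiMe3)2 (2.2 equiv), THF, −78 °C; then oxaziridine, −78 °C; aq. NH4Cl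
Reagents that add atoms: 2-(phenylsulfonyl)-3-phenyloxaziridine, O=S(=O)(N1OC1c1ccccc1)c1ccccc1
Why: Oxaziridine hydroxylation of the enolate (Davis oxidation): C6 is the only enolisable position because C8 is quaternary, and the oxidant should approach from the β face because the C1 and C8 methyl groups and the C5–C4 bond all lie on the α side, giving the 6β-alcohol.

Step 15
Reactants: 30 6β-hydroxy ketone; 21 water
Product: 31 (1R)-9β-(tert-butyldimethylsilyloxy)-6β,8β-dihydroxy-1,8α-dimethyl-5β-H-bicyclo[5.3.0]decane-4,7-dione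
Conditions: PPTS, acetone/H2O (10:1), 50 °C
Reagents that add atoms: water, O
Why: Mild acid-catalysed ketal hydrolysis in acetone should free the C4 ketone while the silyl ether survives, the mildness being chosen to avoid epimerisation at C5 and β-elimination of the C6 hydroxyl.

Step 16
Reactants: 31 4,7-dione; 32 isopropylmagnesium chloride
Product: 33 (1R)-9β-(tert-butyldimethylsilyloxy)-4α,6β,8β-trihydroxy-4β-isopropyl-1,8α-dimethyl-5β-H-bicyclo[5.3.0]decan-7-one
Conditions: i-PrMgCl (excess), CeCl3, THF, −78 °C; aq. NH4Cl
Reagents that add atoms: isopropylmagnesium chloride, CC(C)[Mg]Cl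
Why: Organocerium 1,2-addition: the weakly basic reagent avoids enolisation and β-hydride reduction, the C7 ketone is shielded between the metal alkoxides at C6 and the quaternary C8, and attack on the cyclopentanone should come from the β face because the C1 methyl group and the C5–C6 bond occupy the α face, giving the 4α-hydroxy-4β-isopropyl centre.

Step 17
Reactants: 34 4-hydroxybenzoic acid; 35 tert-butyldimethylsilyl chloride
Product: 37 4-[(tert-butyldimethylsilyl)oxy]benzoic acid, via silyl ester 36 (not isolated)
Conditions: TBSCl (2.4 equiv), imidazole, DMF, rt; then K2CO3, THF/MeOH/H2O, rt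
Reagents that add atoms: tert-butyldimethylsilyl chloride, CC(C)(C)[Si](C)(C)Cl
Why: Exhaustive silylation followed by selective solvolysis of the labile silyl ester, which cleaves far faster than the aryl silyl ether under mild carbonate, should give the phenol-protected acid.

Step 18
Reactants: 33 triol; 37 4-[(tert-butyldimethylsilyl)oxy]benzoic acid
Product: 38 6β-O-{4-[(tert-butyldimethylsilyl)oxy]benzoyl} ester of 33
Conditions: EDC·HCl, DMAP, CH2Cl2, rt
Reagents that add atoms: 4-[(tert-butyldimethylsilyl)oxy]benzoic acid, CC(C)(C)[Si](C)(C)Oc1ccc(cc1)C(O)=O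
Why: Steglich esterification should acylate the only secondary hydroxyl (C6), since the tertiary C4 and C8 hydroxyls do not react under carbodiimide/DMAP conditions.

Step 19
Reactants: 38 bis-silyl ester
Product: 39 target, (1R)-4α,8β,9β-trihydroxy-6β-(4-hydroxybenzoyloxy)-4β-isopropyl-1,8α-dimethyl-5β-H-bicyclo[5.3.0]decan-7-one
Conditions: HF·pyridine, pyridine/THF, 0 °C to rt
Reagents that add atoms: none
Why: Fluoride-mediated desilylation under buffered, mildly acidic conditions should cleave both the aryl and the secondary alkyl silyl ether without touching the ester, the α-acyloxy ketone or the tertiary alcohols.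

Compound list
1 | 3-methylcyclopentane-1,2-dione | CC1CCC(=O)C1=O | starting material
2 | ethylene glycol | OCCO | starting material
3 | 7-methyl-1,4-dioxaspiro[4.4]nonan-6-one (racemic) | CC1CCC2(OCCO2)C1=O | intermediate
4 | allyl chloroformate | C=CCOC(Cl)=O | starting material
5 | sodium 7-methyl-1,4-dioxaspiro[4.4]non-6-en-6-olate | CC1=C([O-])C2(OCCO2)CC1.[Na+] | intermediate (not isolated)
6 | allyl 7-methyl-1,4-dioxaspiro[4.4]non-6-en-6-yl carbonate | C=CCOC(=O)OC1=C(C)CCC12OCCO2 | intermediate
7 | (R)-7-allyl-7-methyl-1,4-dioxaspiro[4.4]nonan-6-one | C=CC[C@@]1(C)CCC2(OCCO2)C1=O | intermediate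
8 | ozone | [O-][O+]=O | starting material
9 | methanol | CO | starting material
10 | methyl 2-[(7R)-7-methyl-6-oxo-1,4-dioxaspiro[4.4]nonan-7-yl]acetate | COC(=O)C[C@@]1(C)CCC2(OCCO2)C1=O | intermediate
11 | vinylmagnesium bromide | C=C[Mg]Br | starting material
12 | dichlorocerium alkoxide of the tertiary vinyl carbinol (oxygen cis to the acetate arm) | COC(=O)C[C@@]1(C)CCC2(OCCO2)[C@@]1(C=C)O[Ce](Cl)Cl | intermediate (not isolated)
13 | (3aR,6aS)-3a-methyl-6a-vinyltetrahydrospiro[cyclopenta[b]furan-6,2'-[1,3]dioxolan]-2(3H)-one (cis-fused) | O=C1C[C@@]2(C)CCC3(OCCO3)[C@@]2(C=C)O1 | intermediate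
14 | 1,1-dibromoethane | CC(Br)Br | starting material
15 | (3aR,6aS)-2-[(Z)-ethylidene]-3a-methyl-6a-vinylhexahydrospiro[cyclopenta[b]furan-6,2'-[1,3]dioxolane] | C/C=C1/C[C@@]2(C)CCC3(OCCO3)[C@@]2(C=C)O1 | intermediate
16 | (1R)-4,4-ethylenedioxy-1,8-dimethylbicyclo[5.3.0]dec-5-en-9-one (C8 epimers) | O1CCOC12CC[C@]3(C)CC(=O)C(C)CC=C23 | intermediate
17 | trifluoromethanesulfonic anhydride | O=S(=O)(OS(=O)(=O)C(F)(F)F)C(F)(F)F | starting material
18 | (1R)-4,4-ethylenedioxy-1,8-dimethylbicyclo[5.3.0]deca-5,8-dien-9-yl trifluoromethanesulfonate | O1CCOC12CC[C@]3(C)CC(OS(=O)(=O)C(F)(F)F)=C(C)CC=C23 | intermediate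
19 | (1R)-4,4-ethylenedioxy-1,8-dimethylbicyclo[5.3.0]deca-5,8-diene | O1CCOC12CC[C@]3(C)CC=C(C)CC=C23 | intermediate
20 | N-methylmorpholine N-oxide | C[N+]1([O-])CCOCC1 | starting material
21 | water | O | starting material
22 | (1R)-4,4-ethylenedioxy-1,8α-dimethylbicyclo[5.3.0]dec-5-ene-8β,9β-diol | O1CCOC12CC[C@]3(C)C[C@H](O)[C@](C)(O)CC=C23 | intermediate
23 | tert-butyldimethylsilyl trifluoromethanesulfonate | CC(C)(C)[Si](C)(C)OS(=O)(=O)C(F)(F)F | starting material
24 | 9β-O-TBS ether of 22 (8β-OH free) | O1CCOC12CC[C@]3(C)C[C@H](O[Si](C)(C)C(C)(C)C)[C@](C)(O)CC=C23 | intermediate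
25 | tert-butyl hydroperoxide | CC(C)(C)OO | starting material
26 | (1R)-9β-(TBSO)-4,4-ethylenedioxy-8β-hydroxy-1,8α-dimethylbicyclo[5.3.0]dec-5-en-7-one | O1CCOC12CC[C@]3(C)C[C@H](O[Si](C)(C)C(C)(C)C)[C@](C)(O)C(=O)C=C23 | intermediate
27 | trans-fused 5β-H ketone: (1R)-9β-(TBSO)-4,4-ethylenedioxy-8β-hydroxy-1,8α-dimethylbicyclo[5.3.0]decan-7-one | O1CCOC12CC[C@]3(C)C[C@H](O[Si](C)(C)C(C)(C)C)[C@](C)(O)C(=O)C[C@H]32 | intermediate
28 | 2-(phenylsulfonyl)-3-phenyloxaziridine | O=S(=O)(N1OC1c1ccccc1)c1ccccc1 | starting material
29 | dipotassium C6=C7 enolate / C8 alkoxide of 27 | O1CCOC12CC[C@]3(C)C[C@H](O[Si](C)(C)C(C)(C)C)[C@](C)([O-])C([O-])=C[C@H]32.[K+].[K+] | intermediate (not isolated)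
30 | 6β,8β-dihydroxy-7-ketone with 9β-OTBS and 4-ketal, 5β-H | O1CCOC12CC[C@]3(C)C[C@H](O[Si](C)(C)C(C)(C)C)[C@](C)(O)C(=O)[C@H](O)[C@H]32 | intermediate
31 | (1R)-9β-(TBSO)-6β,8β-dihydroxy-1,8α-dimethyl-5β-H-bicyclo[5.3.0]decane-4,7-dione | O=C1CC[C@]2(C)C[C@H](O[Si](C)(C)C(C)(C)C)[C@](C)(O)C(=O)[C@H](O)[C@H]21 | intermediate
32 | isopropylmagnesium chloride | CC(C)[Mg]Cl | starting material
33 | (1R)-9β-(TBSO)-4α,6β,8β-trihydroxy-4β-isopropyl-1,8α-dimethyl-5β-H-bicyclo[5.3.0]decan-7-one | CC(C)[C@]1(O)CC[C@]2(C)C[C@H](O[Si](C)(C)C(C)(C)C)[C@](C)(O)C(=O)[C@H](O)[C@H]21 | intermediate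
34 | 4-hydroxybenzoic acid | OC(=O)c1ccc(O)cc1 | starting material
35 | tert-butyldimethylsilyl chloride | CC(C)(C)[Si](C)(C)Cl | starting material
36 | tert-butyldimethylsilyl 4-[(tert-butyldimethylsilyl)oxy]benzoate | CC(C)(C)[Si](C)(C)OC(=O)c1ccc(O[Si](C)(C)C(C)(C)C)cc1 | intermediate (not isolated)
37 | 4-[(tert-butyldimethylsilyl)oxy]benzoic acid | CC(C)(C)[Si](C)(C)Oc1ccc(cc1)C(O)=O | intermediate
38 | 6β-O-[4-(TBSO)benzoyl] ester of 33 | CC(C)[C@]1(O)CC[C@]2(C)C[C@H](O[Si](C)(C)C(C)(C)C)[C@](C)(O)C(=O)[C@H](OC(=O)c3ccc(O[Si](C)(C)C(C)(C)C)cc3)[C@H]21 | intermediate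
39 | CNP0241001.1 | CC(C)[C@]1(O)CC[C@]2(C)C[C@H](O)[C@](C)(O)C(=O)[C@H](OC(=O)c3ccc(O)cc3)[C@H]21 | target

Total step count: 19. Longest linear sequence: 18 (steps 1–16, 18 and 19).

Three steps most likely to fail

Step 7. At the temperature required, the exocyclic enol ether may migrate into the ring or hydrolyse before it rearranges, or the two fully substituted carbons flanking C5 may slow the shift so that thermal decomposition competes. The fallback replaces the sigmatropic ring expansion by ring-closing metathesis and sets out from ketone 7. Addition of 3-methylbut-3-enylmagnesium bromide (CeCl3, THF, −78 °C) to the C5 carbonyl should give the tertiary carbinol F1, whose C5 configuration is immaterial. Ring-closing metathesis of its allyl and 1,1-disubstituted alkene termini with the second-generation Grubbs catalyst RuCl2(=CHPh)(PCy3)(H2IMes) in CH2Cl2 at 40 °C should close the seven-membered ring through the C8=C9 bond and give the bicyclic alcohol F2. Dehydration with the Burgess reagent (benzene, 50 °C) can proceed only towards C6, because C4 and C1 bear no hydrogen, and the route is rejoined at diene 19.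

Step 6. The titanium–zinc reagent may react sluggishly with the lactone or open it reductively, and the acid-sensitive enol ether may be lost during isolation. The fallback replaces carbonyl alkylidenation by cycloisomerisation of an alkynol and sets out from lactone 13. Reduction with i-Bu2AlH (CH2Cl2, −78 °C) should give the lactol F3. Seyferth–Gilbert homologation with the Ohira–Bestmann reagent (K2CO3, MeOH) should give the terminal alkynol F4. Double deprotonation (n-BuLi, THF, −78 °C) and C-methylation with iodomethane should give the but-2-ynyl carbinol F5. Base-mediated 5-exo-dig hydroalkoxylation (KOt-Bu cat., DMSO, rt), an anti addition across the alkyne, should deliver the (Z)-enol ether, and the route is rejoined at 15.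

Step 8. Regiocontrol of enolisation may be lost (triflation towards C10), or traces of triflic acid may damage the ketal. The fallback replaces enol triflate reduction by a regiospecific carbonyl-to-alkene transposition and sets out from ketone 16. Dehydrogenation with IBX (DMSO, 70 °C) can introduce only the C7=C8 double bond, because C1 is quaternary, and should give the dienone F6. Condensation with p-toluenesulfonyl hydrazide (MeOH, rt) should give the tosylhydrazone F7. Reduction with catecholborane (CHCl3, 0 °C) followed by NaOAc·3H2O (reflux) should pass through the allylic diazene, whose 1,5-hydrogen shift puts hydrogen on C7 and moves the double bond to C8=C9; the route is rejoined at diene 19.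

Further compounds
F1 | step 7 | (7R)-7-allyl-7-methyl-6-(3-methylbut-3-en-1-yl)-1,4-dioxaspiro[4.4]nonan-6-ol (C6 epimers) | C=CC[C@@]1(C)CCC2(OCCO2)C1(O)CCC(C)=C
F2 | step 7 | (1R)-4,4-ethylenedioxy-1,8-dimethylbicyclo[5.3.0]dec-8-en-5-ol (C5 epimers) | O1CCOC12CC[C@]3(C)CC=C(C)CCC23O
F3 | step 6 | lactol of 13: (3aR,6aS)-3a-methyl-6a-vinylhexahydrospiro[cyclopenta[b]furan-6,2'-[1,3]dioxolan]-2-ol (anomers) | OC1C[C@@]2(C)CCC3(OCCO3)[C@@]2(C=C)O1
F4 | step 6 | 7-methyl-7-(prop-2-yn-1-yl)-6-vinyl-1,4-dioxaspiro[4.4]nonan-6-ol (hydroxyl cis to the propargyl arm, C7 as in 13) | C#CC[C@@]1(C)CCC2(OCCO2)[C@]1(O)C=C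
F5 | step 6 | 7-(but-2-yn-1-yl)-7-methyl-6-vinyl-1,4-dioxaspiro[4.4]nonan-6-ol (hydroxyl cis to the butynyl arm) | CC#CC[C@@]1(C)CCC2(OCCO2)[C@]1(O)C=C
F6 | step 8 | (1R)-4,4-ethylenedioxy-1,8-dimethylbicyclo[5.3.0]deca-5,7-dien-9-one | O1CCOC12CC[C@]3(C)CC(=O)C(C)=CC=C23
F7 | step 8 | p-toluenesulfonylhydrazone of F6 | O1CCOC12CC[C@]3(C)CC(=NNS(=O)(=O)c4ccc(C)cc4)C(C)=CC=C23
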